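## Retrosynthetic overview

1. Core: meso-2,3-dimethylsuccinic acid (1) → cis-anhydride (2). Its mirror symmetry is broken by Rh-catalysed enantioselective arylation with the arylzinc from bromide 3, giving keto acid 4 (C7–C1 bond; C8 and C8' fixed together). One-pot mixed-hydride reduction gives alcohol 5.
2. Ether arm: syringol (6) → bromophenol 7; C8''–O bond by Mitsunobu inversion of methyl (R)-lactate (8) → 9; C7''–C1'' bond by chelation-controlled addition of the Grignard reagent of 3 → threo bromide 10.
3. Union: C7'–C1' (sp3–sp2) bond by deoxygenative Ni/photoredox arylation of 5 with 10 → 11; double debenzylation → target 12.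
4. Rings: no ring is built. The three arenes are bought intact (3 used twice, 6 once); the only ring made is anhydride 2 (step 1), opened in step 2.

The sense of induction of t-Bu-PHOX in step 2 is not assigned in advance; this must be established on the first run, and both ligand enantiomers are commercial (nothing else changes with the choice).

## Route

**Step 1**
Reactants: 1, meso-(2R,3S)-2,3-dimethylsuccinic acid
Product: 2, cis-(3R,4S)-3,4-dimethyloxolane-2,5-dione (meso anhydride)
Conditions: AcCl (neat), reflux, 2 h; evaporate
Reagents that add atoms: none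
Why: Cyclodehydration of a 1,4-diacid; the meso acid can only give the cis anhydride, and the acidic, base-free conditions do not epimerise the α-carbons.

**Step 2 (key step)**
Reactants: 2, cis-3,4-dimethyloxolane-2,5-dione; 3, 1-(benzyloxy)-4-bromo-2-methoxybenzene (used as its arylzinc triflate)
Product: 4, (2S,3R)-4-[4-(benzyloxy)-3-methoxyphenyl]-2,3-dimethyl-4-oxobutanoic acid
Conditions: 3, n-BuLi, THF, −78 °C; Zn(OTf)2, −78 °C → rt; then 2, [Rh(cod)Cl]2 (4 mol %), t-Bu-PHOX (8 mol %, the enantiomer that gives 4), THF, 50 °C; 1 M HCl; crystallise (dicyclohexylammonium salt) to ≥99 % ee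
Reagents that add atoms: none (3 is a reactant; Li, Zn, Rh are not retained)
Why: Rh/PHOX-catalysed enantioselective desymmetrising acyl cross-coupling (Negishi-type, known for this anhydride with electron-rich arylzincs): the chiral Rh complex inserts into one of the two enantiotopic C(O)–O bonds (the carbonyl next to the R carbon), and aryl transfer and reductive elimination give the keto acid, so the absolute configuration of both methyl-bearing carbons (future C8 and C8') is fixed in one step without touching them.

**Step 3**
Reactants: 4, keto acid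
Product: 5, (2S,3S)-4-[4-(benzyloxy)-3-methoxyphenyl]-2,3-dimethylbutan-1-ol
Conditions: LiAlH4 (3 equiv), Et2O–THF, 0 °C; then AlCl3 (3 equiv), 0 °C → reflux; Rochelle salt work-up
Reagents that add atoms: none (hydride only)
Why: Mixed-hydride (chloroalane) reduction: LiAlH4 takes CO2H to CH2OH and the ketone to the benzylic alkoxide, then AlH2Cl ionises the p-alkoxybenzylic C–O bond (directly or via the 2-aryl-tetrahydrofuran) and delivers hydride; the stereocentres are not reacting carbons and the ketone is reduced before it can enolise.

**Step 4**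
Reactants: 6, 2,6-dimethoxyphenol (syringol)
Product: 7, 4-bromo-2,6-dimethoxyphenol
Conditions: NBS (1.0 equiv), NaH (cat.), CHCl3, −45 °C → rt
Reagents that add atoms: N-bromosuccinimide, O=C1CCC(=O)N1Br
Why: Electrophilic aromatic bromination; the free OH directs para and both ortho positions are blocked by OMe.

**Step 5**
Reactants: 7, 4-bromo-2,6-dimethoxyphenol; 8, methyl (R)-lactate
Product: 9, methyl (2S)-2-(4-bromo-2,6-dimethoxyphenoxy)propanoate
Conditions: PPh3, DIAD, THF, 0 °C → rt
Reagents that add atoms: none (8 is a reactant)
Why: Mitsunobu etherification; SN2 displacement of the activated lactate oxygen by the phenol with clean inversion (R → S) sets C8''.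

**Step 6**
Reactants: 9, aryloxy ester; 3, 1-(benzyloxy)-4-bromo-2-methoxybenzene (used as its Grignard reagent)
Product: 10, (1S,2S)-1-[4-(benzyloxy)-3-methoxyphenyl]-2-(4-bromo-2,6-dimethoxyphenoxy)propan-1-ol (threo)
Conditions: DIBAL-H (1.05 equiv), CH2Cl2, −78 °C; then ArMgBr (from 3, Mg, THF; 2.5 equiv), MgBr2·OEt2, −78 → −20 °C; chromatography removes the minor erythro isomer
Reagents that add atoms: none (3 is a reactant)
Why: Tandem ester half-reduction/Grignard addition: the α-aryloxy aldehyde is released from the aluminium hemiacetal only in the presence of Mg(II) and is never isolated (no epimerisation at C8''), and Cram-chelate addition (Mg bridging C=O and the aryloxy/ortho-OMe oxygens) brings the aryl group in on the face bearing H rather than CH3, giving the syn (threo, 7''S,8''S) alcohol; the ring-B bromide is inert to DIBAL and ArMgBr.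

**Step 7**
Reactants: 5, primary alcohol; 10, aryl bromide
Product: 11, (1S,2S)-1-[4-(benzyloxy)-3-methoxyphenyl]-2-{4-[(2R,3S)-4-[4-(benzyloxy)-3-methoxyphenyl]-2,3-dimethylbutyl]-2,6-dimethoxyphenoxy}propan-1-ol
Conditions: 5 (1.2 equiv), 5,7-di-tert-butyl-3-phenylbenzoxazolium BF4, pyridine, MTBE, rt, 15 min; then 10, NiBr2·dtbbpy (5 mol %), [Ir(ppy)2(dtbbpy)]PF6 (1.5 mol %), quinuclidine, phthalimide, DMA, 450 nm LEDs, rt
Reagents that add atoms: none
Why: Ni/photoredox deoxygenative C(sp3)–C(sp2) arylation of an alcohol: the benzoxazolium adduct of 5 is oxidised, deprotonated and undergoes β-scission to the primary C7' radical, which is captured by the Ar–Ni species from 10 and reductively eliminated; the radical carbon is not stereogenic, the adjacent stereocentre is untouched, and only 5 is pre-activated so the secondary OH of 10 is a spectator.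

**Step 8**
Reactants: 11, bis-benzyl ether
Product: 12, (+)-(7''S,8S,8'R,8''S)-4,4''-dihydroxy-3,3',3'',5'-tetramethoxy-4',8''-oxy-8,8'-sesquineolignan-7''-ol (target)
Conditions: H2 (1 atm), 10 % Pd/C, EtOAc–EtOH, rt
Reagents that add atoms: none
Why: Hydrogenolysis of the two benzyl aryl ethers; under neutral conditions the β-aryloxy benzylic alcohol at C7'' is retained and no stereocentre is involved.

## Compound list

1 | meso-(2R,3S)-2,3-dimethylsuccinic acid | OC(=O)[C@H](C)[C@H](C)C(=O)O | starting material
2 | cis-(3R,4S)-3,4-dimethyloxolane-2,5-dione | O=C1[C@H](C)[C@H](C)C(=O)O1 | intermediate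
3 | 1-(benzyloxy)-4-bromo-2-methoxybenzene | COc1cc(Br)ccc1OCc1ccccc1 | starting material
4 | (2S,3R)-4-[4-(benzyloxy)-3-methoxyphenyl]-2,3-dimethyl-4-oxobutanoic acid | COc1cc(C(=O)[C@H](C)[C@H](C)C(=O)O)ccc1OCc1ccccc1 | intermediate
5 | (2S,3S)-4-[4-(benzyloxy)-3-methoxyphenyl]-2,3-dimethylbutan-1-ol | COc1cc(C[C@H](C)[C@H](C)CO)ccc1OCc1ccccc1 | intermediate
6 | 2,6-dimethoxyphenol (syringol) | COc1cccc(OC)c1O | starting material
7 | 4-bromo-2,6-dimethoxyphenol | COc1cc(Br)cc(OC)c1O | intermediate
8 | methyl (R)-lactate | C[C@@H](O)C(=O)OC | starting material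
9 | methyl (2S)-2-(4-bromo-2,6-dimethoxyphenoxy)propanoate | C[C@H](Oc1c(OC)cc(Br)cc1OC)C(=O)OC | intermediate
10 | (1S,2S)-1-[4-(benzyloxy)-3-methoxyphenyl]-2-(4-bromo-2,6-dimethoxyphenoxy)propan-1-ol | COc1cc(Br)cc(OC)c1O[C@@H](C)[C@@H](O)c1ccc(OCc2ccccc2)c(OC)c1 | intermediate
11 | (1S,2S)-1-[4-(benzyloxy)-3-methoxyphenyl]-2-{4-[(2R,3S)-4-[4-(benzyloxy)-3-methoxyphenyl]-2,3-dimethylbutyl]-2,6-dimethoxyphenoxy}propan-1-ol | COc1cc(C[C@H](C)[C@H](C)Cc2cc(OC)c(O[C@@H](C)[C@@H](O)c3ccc(OCc4ccccc4)c(OC)c3)c(OC)c2)ccc1OCc1ccccc1 | intermediate
12 | (+)-(7''S,8S,8'R,8''S)-4,4''-dihydroxy-3,3',3'',5'-tetramethoxy-4',8''-oxy-8,8'-sesquineolignan-7''-ol | COc1cc(C[C@H](C)[C@H](C)Cc2cc(OC)c(O[C@@H](C)[C@@H](O)c3ccc(O)c(OC)c3)c(OC)c2)ccc1O | target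

## Summary

Total step count: 8 (7 if anhydride 2 is bought rather than made).
Longest linear sequence: 5 steps (1 → 2 → 3 → 7 → 8, or 4 → 5 → 6 → 7 → 8).

Three steps most likely to fail, each with a fallback:

- **Step 7 (fragment union).** Risks are the electron-rich aryl bromide and the free secondary OH of 10 under Ni/photoredox conditions. Fallback: convert 5 to the primary iodide (I2, PPh3, imidazole), make the alkylzinc (Zn, LiCl) and run a Pd/SPhos Negishi coupling with 10 (or its TES ether), replacing the radical coupling with a two-electron one.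
- **Step 3 (one-pot deoxygenation and acid reduction).** Risks are styrene formation from the benzylic cation (yield loss) and partial loss of the benzyl ether to the Lewis acid. Fallback: a non-cationic route: methyl ester of 4 → tosylhydrazone → catecholborane/NaOAc reduction, then LiAlH4 to 5.
- **Step 2 (key desymmetrisation).** An ee of only about 85–90 % would carry through as a C8/C8' diastereomer of 12 that is very hard to remove, and the ligand sense needs confirming. Fallback: reduce 1 to meso-2,3-dimethylbutane-1,4-diol and desymmetrise it by lipase/vinyl acetate monoacetylation; deoxygenative arylation of the free CH2OH with 3 and acetate removal give 5 with no benzylic ketone. Either monoacetate enantiomer is usable because the order of the two arylations (3, then 10, or the reverse) can be swapped.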